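You cannot read the effect of spacing off the earlier runs: each of them adds its portions every 8.0 min. One quantity has to carry those runs over to wider spacings.

| flask | starting material | salt in the second phase | spent carrier | remark | time | volume of the second phase over the first |
|---|---|---|---|---|---|---|
| north-east | 24 mM (in portions, 3) | 47 mM | 1.2 mM | run made earlier; portions every 8.0 min |  |  |
| north | 35 mM (in portions, 3) | 47 mM | 1.2 mM | run made earlier; portions every 8.0 min |  |  |
| north-west | 47 mM (in portions, 3) | 47 mM | 1.8 mM | run made earlier; portions every 8.0 min |  |  |
| theta | 47 mM (in portions, 3) | 47.0 mM | 1.2 mM | the portions of starting material follow each other after 8.0 min, the first at the start | 80 min | 1.0 |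
| delta | 47 mM (in portions, 3) | 47.0 mM | 1.2 mM | the portions of starting material follow each other after 12 min, the first at the start | 80 min | 1.0 |
| epsilon | 47 mM (in portions, 3) | 47.0 mM | 1.2 mM | the portions of starting material follow each other after 20 min, the first at the start | 80 min | 1.0 |
| gamma | 47 mM (in portions, 3) | 47.0 mM | 1.2 mM | the portions of starting material follow each other after 25 min, the first at the start | 80 min | 1.0 |

- north-east (time / min: target / %): 12.0: 22; 25.0: 53; 40.0: 74; 50.0: 80; 60.0: 90
- north (time / min: target / %): 12.0: 20; 25.0: 44; 40.0: 61; 50.0: 73; 60.0: 77
- north-west (time / min: target / %): 5.00: 13; 10.0: 17; 20.0: 40; 30.0: 51; 60.0: 74

(standard deviation of a reading: 2 percentage points)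

- charges count per volume of the first phase; a concentration in a rate is the amount of a species over the volume of its own phase; every rate counts per litre of the first phase
- the earlier runs hold the two phases in the same ratio of volumes as the flask asked about
- "hardly changes" means that all values lie within two and a half points (for a concentration: within two and a half percent of the largest)

- amount of target at the end, in percent of the starting material charged for theta, delta, epsilon, gamma, in this order
- how that number moves from the first to the last of them (rises, then falls / falls, then rises / rises all the way / hardly changes / falls all the way)

**Carrier dose.** With 3 equal portions the middle one arrives one interval late, so the average delay is one interval. The mean stay of the charge is therefore the time minus that interval. I take the rate to follow the carrier, so I multiply the mean stay by c(spent carrier) and call the product the dose. At the end it is 5.18 M·s for theta and 3.96 M·s for gamma.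

**What matters.** An error of 0.240 mM in c(spent carrier) changes the dose by the same fraction, and at the slope between the last two north-west readings that moves my estimate for theta by about 7.4 percentage points, so the carrier has to be known well. A north-west reading off by 2 points shifts the answer by roughly that amount. The volume ratio matches the earlier runs and needs no care. The charge matters as well: at 60.0 min with the same carrier, the north-east run stands at 90 % from 24 mM and the north run at 77 % from 35 mM, so I read from the north-west run.

**Two rounds.** The north-west run has the full charge, and its readings at 30.0 min and 60.0 min stand at doses 2.38 M·s and 5.62 M·s. In a first round, treating the decay as pseudo-first-order in dose, gamma comes to 64.1 %.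

Now put that answer back in. It lies between those two north-west readings, so my rule need hold over that stretch and no further: as a working assumption, I let the ratio of target to unreacted rise straight with dose there. In the north-west run that ratio goes from 1.04 to 2.85. This reads as 0.557 /M/s, the dose gain: the rise of the ratio per unit of dose. Going back from the north-west reading, theta has a ratio of 2.61, which is 72.3 %, and gamma comes to 65.8 %.

**The forecast.** It gave 73 %, 72 %, 69 % and 66 %, so the yield falls all the way, on the ground that “the last portion has only 30 min in an already inhibited mixture”.

**The flask.** It gives 72.5 %, 71.7 %, 69.3 % and 67.2 %: the yield falls all the way.

    starting material → decomposition product (k = 1.50 × 10⁻⁷ /s)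
    spent carrier + salt in the second phase ⇌ fresh carrier + spent salt in the second phase (K = 18.0, k = 0.410 /M/s)
    starting material + fresh carrier ⇌ target + spent carrier (K = 2.90, k = 1.70 /M/s)

**Gamma's dose.** Start from theta's 72.5 % and take off the dose gamma loses, 1.22 M·s, at the dose gain 0.557 /M/s. The ratio drops to 1.95, which is 66.1 % of target, and gamma gave 67.2 %. Part of what holds gamma down is target and spent carrier falling back to starting material and fresh carrier: with that step removed, gamma ends at 77.0 % instead of 67.2 %. The same gamma flask left ten times as long reaches 86.9 %.

(The runs are simulated from invented constants; noise was put on by code.)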